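**Plan**
- Retrosynthetic cuts: the 19 benzyl ethers and the two gallate C–O bonds; then, in each of the two upper flavan units, the C3–O/C2–H pair, the C2=C3 bond of ring C, and the C4–C4a aryl bond. The bottom unit stays intact.
- Enabling feature: in ring C of the top unit, C2 carries O1 and ring B and is bonded to C3. The C2=C3 bond can therefore be made as the double bond of a cyclic enol ether, from an O1 aryl ester of the ring-B acid and a vinyl group on C4.
- Forward order: a vinyl carbinol carrying ring A of the middle unit is joined to ring A of the top unit; the ester is closed to the top flav-2-ene and converted to the top flavan-3-ol. The para phenol is then freed and the same four operations, with a catechin-8-yl vinyl carbinol, build ring C of the middle unit. Double galloylation and hydrogenolysis finish.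
- Stereochemistry: both C4 centres come from ligand-controlled iridium allylic substitution. Each C4 aryl sends the epoxidation to the opposite face and hydride opens C2 with inversion (2,3-cis-3,4-trans). The bottom unit is (+)-catechin.

Key step: step 6

Assumption: the (S)-ligand is taken to send the arene to the Si face of the aryl-bearing allyl terminus in steps 4 and 13; if the sense is opposite, its antipode is used in both.
Remark: compounds 5, 7 and 25 are treated as purchased. Bn = benzyl, Ar = 3,4-bis(benzyloxy)phenyl, MOM = methoxymethyl, TBS = tert-butyldimethylsilyl; flavan numbering (O1, C2, C3, C4, C4a, C5–C8, C8a) is used for every chroman unit.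

**Route**

Step 1
Reactants: 1 2,4,6-trihydroxybenzaldehyde
Product: 2 2,6-dihydroxy-4-(methoxymethoxy)benzaldehyde
Conditions: MOMCl (1.05 equiv), i-Pr2NEt, CH2Cl2, 0 °C
Reagents that add atoms: chloromethyl methyl ether, COCCl
Why: Williamson-type O-alkylation; the 4-OH is the only hydroxyl not hydrogen-bonded to the formyl group, is the most acidic, and should react first.

Step 2
Reactants: 2 2,6-dihydroxy-4-(methoxymethoxy)benzaldehyde
Product: 3 2,6-bis(benzyloxy)-4-(methoxymethoxy)benzaldehyde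
Conditions: BnBr, K2CO3, DMF, 60 °C
Reagents that add atoms: benzyl bromide, BrCc1ccccc1
Why: Williamson etherification of the two chelated phenols under forcing carbonate conditions, to which the MOM acetal is inert.

Step 3
Reactants: 3 2,6-bis(benzyloxy)-4-(methoxymethoxy)benzaldehyde
Product: 4 1-[2,6-bis(benzyloxy)-4-(methoxymethoxy)phenyl]prop-2-en-1-ol (racemic)
Conditions: CH2=CHMgBr, THF, −78 → 0 °C
Reagents that add atoms: vinylmagnesium bromide, C=C[Mg]Br
Why: Grignard 1,2-addition to the aldehyde; the racemate is acceptable because the next step is stereoconvergent.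

Step 4
Reactants: 4 1-[2,6-bis(benzyloxy)-4-(methoxymethoxy)phenyl]prop-2-en-1-ol; 5 3,5-bis(benzyloxy)phenol (3 equiv)
Product: 6 3,5-bis(benzyloxy)-2-{(1R)-1-[2,6-bis(benzyloxy)-4-(methoxymethoxy)phenyl]prop-2-en-1-yl}phenol
Conditions: [Ir(cod)Cl]2 (4 mol %), (S)-BINOL-derived N-(dibenzo[b,f]azepin-5-yl) phosphoramidite–olefin ligand (16 mol %), Zn(OTf)2 (10 mol %), 1,2-dichloroethane, 25 °C
Reagents that add atoms: none
Why: Iridium-catalysed enantioselective allylic substitution of Friedel–Crafts type, with loss of water: acid-assisted ionisation of racemic 4 gives an (η3-allyl)iridium complex in which both carbinol enantiomers converge, and the phenol adds through the carbon ortho to its hydroxyl (the site at which this phenol is C-alkylated by cinnamyl cations) to the aryl-bearing terminus from the ligand-defined Si face, setting C4 as (R); ortho-substituted aryl vinyl carbinols lie within the scope of this catalyst system.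

Step 5
Reactants: 6 phenol from step 4; 7 3,4-bis(benzyloxy)benzoic acid
Product: 8 3,5-bis(benzyloxy)-2-{(1S)-1-[2,6-bis(benzyloxy)-4-(methoxymethoxy)phenyl]prop-2-en-1-yl}phenyl 3,4-bis(benzyloxy)benzoate
Conditions: DCC, DMAP (cat.), CH2Cl2, 0 °C → rt
Reagents that add atoms: none
Why: Steglich esterification of the only free hydroxyl; the stereocentre is untouched and its descriptor changes only through substituent priorities.

Step 6
Reactants: 8 aryl 3,4-bis(benzyloxy)benzoate from step 5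
Product: 9 (4S)-5,7-bis(benzyloxy)-2-Ar-4-[2,6-bis(benzyloxy)-4-(methoxymethoxy)phenyl]-4H-chromene (flav-2-ene of the top unit)
Conditions: TiCl4, TMEDA, Zn, PbCl2 (cat.), CH3CHBr2, THF/CH2Cl2, 0 → 65 °C
Reagents that add atoms: none
Why: The titanium ethylidene formed in the flask exchanges with the terminal vinyl group by [2+2]/retro-[2+2], releasing propene and placing titanium on the former vinyl CH (the future C3); this alkylidene adds across the neighbouring ester C=O and the oxatitanacyclobutane collapses to the C2=C3 bond and a titanium oxo species. The closest known reaction is the olefinic-ester cyclisation with the reduced-titanium alkylidene reagent (TiCl4/TMEDA/Zn/PbCl2/1,1-dibromoalkane) that delivers cyclic enol ethers such as glycals and oxepenes, i.e. a carbonyl–olefin metathesis. Ring C closes as a six-membered ring by 6-exo-trig attack of the alkylidene carbon on the ester carbonyl carbon, the carbonyl oxygen leaving the ring. No stereocentre is created. The step needs ring closure to win over plain ethylidenation of the carbonyl and needs C4 to keep its configuration: the unhindered monosubstituted vinyl group should capture the reagent first, the ortho-flanked electron-rich benzoate is slow in intermolecular olefination yet sits six atoms from the alkylidene carbon, no second ester is present, and the C4–H is not acidic in this aprotic, non-basic medium.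

Step 7
Reactants: 9 flav-2-ene from step 6
Product: 11 (2R,3R,4S)-5,7-bis(benzyloxy)-2-Ar-4-[2,6-bis(benzyloxy)-4-(methoxymethoxy)phenyl]chroman-3-ol, via epoxide 10 (not isolated)
Conditions: dimethyldioxirane, acetone/CH2Cl2, −78 → −30 °C; volatiles removed at −30 °C; LiBHEt3, THF, −78 → 0 °C
Reagents that add atoms: dimethyldioxirane, CC1(C)OO1
Why: Epoxidation of the electron-rich enol ether should occur on the face opposite the pseudoaxial C4 aryl (sets C3), and the nucleophilic borohydride should open the 2-aryl glycal-type oxirane at the benzylic, O1-bearing C2 in an SN2 manner with inversion (sets C2), leaving ring B cis to the 3-hydroxyl and trans to the C4 aryl.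

Step 8
Reactants: 11 flavan-3-ol from step 7
Product: 12 3-O-TBS ether of 11
Conditions: TBSOTf, 2,6-lutidine, CH2Cl2, −78 → −20 °C
Reagents that add atoms: tert-butyldimethylsilyl triflate, CC(C)(C)[Si](C)(C)OS(=O)(=O)C(F)(F)F
Why: Silylation of the hindered secondary alcohol with the silyl triflate at low temperature, where the aryl MOM acetal should be left alone, so that no hydroxyl or ester other than the reacting one is present in the second ring closure.

Step 9
Reactants: 12 silyl ether from step 8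
Product: 13 3,5-bis(benzyloxy)-4-[(2R,3R,4S)-5,7-bis(benzyloxy)-2-Ar-3-(TBS-oxy)chroman-4-yl]phenol
Conditions: ZnBr2, n-PrSH, CH2Cl2, 0 °C
Reagents that add atoms: none
Why: Lewis-acid-assisted transfer of the methoxymethyl group to the thiol cleaves the aryl MOM ether within minutes under conditions that benzyl ethers and a hindered secondary TBS ether tolerate.

Step 10
Reactants: 14 (+)-catechin
Product: 15 (2R,3S)-3,5,7-tris(benzyloxy)-2-Ar-chroman (penta-O-benzylcatechin)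
Conditions: NaH, BnBr, DMF, −20 °C → rt
Reagents that add atoms: benzyl bromide, BrCc1ccccc1
Why: Exhaustive Williamson benzylation of the four phenols and the 3-hydroxyl; the 3-O-benzyl group marks the one flavan hydroxyl that must end up free.

Step 11
Reactants: 15 penta-O-benzylcatechin
Product: 16 8-bromo derivative of 15
Conditions: NBS, CH2Cl2, −78 °C → rt
Reagents that add atoms: N-bromosuccinimide, BrN1C(=O)CCC1=O
Why: Electrophilic aromatic bromination at C8, the most nucleophilic position of benzylated flavan-3-ols.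

Step 12
Reactants: 16 8-bromo-penta-O-benzylcatechin
Product: 18 1-[(2R,3S)-3,5,7-tris(benzyloxy)-2-Ar-chroman-8-yl]prop-2-en-1-ol (both C-1 epimers), via aryllithium 17 (not isolated)
Conditions: n-BuLi, THF, −78 °C; acrolein, −78 °C
Reagents that add atoms: acrolein, C=CC=O
Why: Bromine–lithium exchange at low temperature outruns benzylic deprotonation, and the aryllithium adds 1,2 to acrolein; the carbinol configuration is irrelevant for the next step.

Step 13
Reactants: 13 phenol from step 9; 18 catechin-8-yl vinyl carbinol (1.3 equiv)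
Product: 19 3,5-bis(benzyloxy)-2-{(1R)-1-[(2R,3S)-3,5,7-tris(benzyloxy)-2-Ar-chroman-8-yl]prop-2-en-1-yl}-4-[(2R,3R,4R)-5,7-bis(benzyloxy)-2-Ar-3-(TBS-oxy)chroman-4-yl]phenol
Conditions: [Ir(cod)Cl]2 (5 mol %), the (S)-ligand of step 4 (20 mol %), Zn(OTf)2 (10 mol %), 1,2-dichloroethane, 25 → 40 °C
Reagents that add atoms: none
Why: The same iridium-catalysed Friedel–Crafts-type allylic substitution as in step 4, again with loss of water: both carbinol epimers converge on one allyl complex, the only free ring positions of the phenol are the two equivalent carbons ortho to its hydroxyl, the free phenol ring is far more nucleophilic than the fully etherified rings, and the ligand (the nearest stereocentres being remote) should direct Si-face attack to set the middle C4.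

Step 14
Reactants: 19 phenol from step 13; 7 3,4-bis(benzyloxy)benzoic acid
Product: 20 3,4-bis(benzyloxy)benzoate of phenol 19
Conditions: DCC, DMAP (cat.), CH2Cl2, 0 °C → rt
Reagents that add atoms: none
Why: Steglich esterification of the single free hydroxyl.

Step 15
Reactants: 20 ester from step 14
Product: 21 (4R)-5,7-bis(benzyloxy)-2-Ar-6-[(2R,3R,4R)-5,7-bis(benzyloxy)-2-Ar-3-(TBS-oxy)chroman-4-yl]-4-[(2R,3S)-3,5,7-tris(benzyloxy)-2-Ar-chroman-8-yl]-4H-chromene
Conditions: TiCl4, TMEDA, Zn, PbCl2 (cat.), CH3CHBr2, THF/CH2Cl2, 0 → 65 °C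
Reagents that add atoms: none
Why: Second olefinic-ester cyclisation (carbonyl–olefin metathesis through the titanium ethylidene) on the only ester and only alkene of the molecule, closing ring C of the middle unit without touching its C4.

Step 16
Reactants: 21 flav-2-ene from step 15
Product: 23 (2R,3R,4R)-5,7-bis(benzyloxy)-2-Ar-6-[(2R,3R,4R)-5,7-bis(benzyloxy)-2-Ar-3-(TBS-oxy)chroman-4-yl]-4-[(2R,3S)-3,5,7-tris(benzyloxy)-2-Ar-chroman-8-yl]chroman-3-ol, via epoxide 22 (not isolated)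
Conditions: dimethyldioxirane, acetone/CH2Cl2, −78 → −30 °C; volatiles removed at −30 °C; LiBHEt3, THF, −78 → 0 °C
Reagents that add atoms: dimethyldioxirane, CC1(C)OO1
Why: As in step 7, epoxidation should occur anti to the C4 substituent (here the catechin unit) and hydride should open C2 with inversion, giving the 2,3-cis-3,4-trans middle unit.

Step 17
Reactants: 23 alcohol from step 16
Product: 24 diol with free 3-hydroxyls on the top and middle units
Conditions: TBAF, THF, 0 → 45 °C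
Reagents that add atoms: none
Why: Fluoride cleavage of the silyl ether; benzyl ethers are inert.

Step 18
Reactants: 24 diol from step 17; 25 3,4,5-tris(benzyloxy)benzoic acid (first equivalent)
Product: 26 bis[3,4,5-tris(benzyloxy)benzoate] of diol 24 (perbenzylated target)
Conditions: DCC (3 equiv), DMAP, CH2Cl2, rt → 35 °C; 3 equiv of acid 25 in total
Reagents that add atoms: 3,4,5-tris(benzyloxy)benzoic acid (second equivalent of 25), O=C(O)c1cc(OCc5ccccc5)c(OCc5ccccc5)c(OCc5ccccc5)c1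
Why: Double Steglich esterification in which each of the two secondary 3-hydroxyls takes up one equivalent of the acid, the standard way to galloylate 4-substituted flavan-3-ols; the bottom 3-oxygen is blocked as its benzyl ether.

Step 19
Reactants: 26 perbenzylated digallate
Product: 27 CNP0112921.1
Conditions: H2 (1 atm), Pd(OH)2/C, THF/MeOH/H2O, rt
Reagents that add atoms: none
Why: Hydrogenolysis of all 19 benzyl ethers over Pd(OH)2/C, the usual final step for benzylated procyanidin gallates; the esters and the C4–aryl bonds are stable under these neutral conditions.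

**Compound list**
1 | 2,4,6-trihydroxybenzaldehyde | O=Cc1c(O)cc(O)cc1O | starting material
2 | 2,6-dihydroxy-4-(methoxymethoxy)benzaldehyde | O=Cc1c(O)cc(OCOC)cc1O | intermediate
3 | 2,6-bis(benzyloxy)-4-(methoxymethoxy)benzaldehyde | O=Cc1c(OCc5ccccc5)cc(OCOC)cc1OCc5ccccc5 | intermediate
4 | 1-[2,6-bis(benzyloxy)-4-(methoxymethoxy)phenyl]prop-2-en-1-ol, racemic | C=CC(O)c1c(OCc5ccccc5)cc(OCOC)cc1OCc5ccccc5 | intermediate
5 | 3,5-bis(benzyloxy)phenol | Oc1cc(OCc5ccccc5)cc(OCc5ccccc5)c1 | starting material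
6 | 3,5-bis(benzyloxy)-2-{(1R)-1-[2,6-bis(benzyloxy)-4-(methoxymethoxy)phenyl]prop-2-en-1-yl}phenol | C=C[C@@H](c1c(OCc5ccccc5)cc(OCOC)cc1OCc5ccccc5)c1c(OCc5ccccc5)cc(OCc5ccccc5)cc1O | intermediate
7 | 3,4-bis(benzyloxy)benzoic acid | O=C(O)c1ccc(OCc5ccccc5)c(OCc5ccccc5)c1 | starting material
8 | 3,5-bis(benzyloxy)-2-{(1S)-1-[2,6-bis(benzyloxy)-4-(methoxymethoxy)phenyl]prop-2-en-1-yl}phenyl 3,4-bis(benzyloxy)benzoate (same geometry as 6) | C=C[C@@H](c1c(OCc5ccccc5)cc(OCOC)cc1OCc5ccccc5)c1c(OCc5ccccc5)cc(OCc5ccccc5)cc1OC(=O)c1ccc(OCc5ccccc5)c(OCc5ccccc5)c1 | intermediate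
9 | (4S)-5,7-bis(benzyloxy)-2-Ar-4-[2,6-bis(benzyloxy)-4-(methoxymethoxy)phenyl]-4H-chromene | C1=C(c2ccc(OCc5ccccc5)c(OCc5ccccc5)c2)Oc2cc(OCc5ccccc5)cc(OCc5ccccc5)c2[C@@H]1c1c(OCc5ccccc5)cc(OCOC)cc1OCc5ccccc5 | intermediate
10 | (2S,3R,4S)-2,3-epoxide of 9, oxirane trans to the C4 aryl (not isolated) | O3[C@@H]1[C@@H](c4c(OCc5ccccc5)cc(OCOC)cc4OCc5ccccc5)c2c(OCc5ccccc5)cc(OCc5ccccc5)cc2O[C@@]13c1ccc(OCc5ccccc5)c(OCc5ccccc5)c1 | intermediate
11 | (2R,3R,4S)-5,7-bis(benzyloxy)-2-Ar-4-[2,6-bis(benzyloxy)-4-(methoxymethoxy)phenyl]chroman-3-ol (2,3-cis-3,4-trans) | O[C@@H]1[C@@H](c4c(OCc5ccccc5)cc(OCOC)cc4OCc5ccccc5)c2c(OCc5ccccc5)cc(OCc5ccccc5)cc2O[C@@H]1c1ccc(OCc5ccccc5)c(OCc5ccccc5)c1 | intermediate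
12 | 3-O-TBS ether of 11 | CC(C)(C)[Si](C)(C)O[C@@H]1[C@@H](c4c(OCc5ccccc5)cc(OCOC)cc4OCc5ccccc5)c2c(OCc5ccccc5)cc(OCc5ccccc5)cc2O[C@@H]1c1ccc(OCc5ccccc5)c(OCc5ccccc5)c1 | intermediate
13 | 3,5-bis(benzyloxy)-4-[(2R,3R,4S)-5,7-bis(benzyloxy)-2-Ar-3-(TBS-oxy)chroman-4-yl]phenol | CC(C)(C)[Si](C)(C)O[C@@H]1[C@@H](c4c(OCc5ccccc5)cc(O)cc4OCc5ccccc5)c2c(OCc5ccccc5)cc(OCc5ccccc5)cc2O[C@@H]1c1ccc(OCc5ccccc5)c(OCc5ccccc5)c1 | intermediate
14 | (+)-catechin, (2R,3S) | Oc1cc(O)c2c(c1)O[C@H](c1ccc(O)c(O)c1)[C@@H](O)C2 | starting material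
15 | (2R,3S)-3,5,7-tris(benzyloxy)-2-Ar-chroman | O(Cc5ccccc5)c1cc(OCc5ccccc5)c2c(c1)O[C@H](c1ccc(OCc5ccccc5)c(OCc5ccccc5)c1)[C@@H](OCc5ccccc5)C2 | intermediate
16 | (2R,3S)-8-bromo-3,5,7-tris(benzyloxy)-2-Ar-chroman | Brc1c(OCc5ccccc5)cc(OCc5ccccc5)c2c1O[C@H](c1ccc(OCc5ccccc5)c(OCc5ccccc5)c1)[C@@H](OCc5ccccc5)C2 | intermediate
17 | 8-lithio analogue of 16 (not isolated) | [Li]c1c(OCc5ccccc5)cc(OCc5ccccc5)c2c1O[C@H](c1ccc(OCc5ccccc5)c(OCc5ccccc5)c1)[C@@H](OCc5ccccc5)C2 | intermediate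
18 | 1-[(2R,3S)-3,5,7-tris(benzyloxy)-2-Ar-chroman-8-yl]prop-2-en-1-ol, both C-1 epimers | C=CC(O)c1c(OCc5ccccc5)cc(OCc5ccccc5)c2c1O[C@H](c1ccc(OCc5ccccc5)c(OCc5ccccc5)c1)[C@@H](OCc5ccccc5)C2 | intermediate
19 | 3,5-bis(benzyloxy)-2-{(1R)-1-[(2R,3S)-3,5,7-tris(benzyloxy)-2-Ar-chroman-8-yl]prop-2-en-1-yl}-4-[(2R,3R,4R)-5,7-bis(benzyloxy)-2-Ar-3-(TBS-oxy)chroman-4-yl]phenol (top unit geometry as in 13; its C4 descriptor changes by priority only) | CC(C)(C)[Si](C)(C)O[C@@H]1[C@@H](c2c(OCc5ccccc5)cc(O)c(c2OCc5ccccc5)[C@H](c4c(OCc5ccccc5)cc(OCc5ccccc5)c6c4O[C@H](c4ccc(OCc5ccccc5)c(OCc5ccccc5)c4)[C@@H](OCc5ccccc5)C6)C=C)c2c(OCc5ccccc5)cc(OCc5ccccc5)cc2O[C@@H]1c1ccc(OCc5ccccc5)c(OCc5ccccc5)c1 | intermediate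
20 | 3,4-bis(benzyloxy)benzoate of phenol 19 | CC(C)(C)[Si](C)(C)O[C@@H]1[C@@H](c2c(OCc5ccccc5)cc(OC(=O)c3ccc(OCc5ccccc5)c(OCc5ccccc5)c3)c(c2OCc5ccccc5)[C@H](c4c(OCc5ccccc5)cc(OCc5ccccc5)c6c4O[C@H](c4ccc(OCc5ccccc5)c(OCc5ccccc5)c4)[C@@H](OCc5ccccc5)C6)C=C)c2c(OCc5ccccc5)cc(OCc5ccccc5)cc2O[C@@H]1c1ccc(OCc5ccccc5)c(OCc5ccccc5)c1 | intermediate
21 | (4R)-5,7-bis(benzyloxy)-2-Ar-6-[(2R,3R,4R)-5,7-bis(benzyloxy)-2-Ar-3-(TBS-oxy)chroman-4-yl]-4-[(2R,3S)-3,5,7-tris(benzyloxy)-2-Ar-chroman-8-yl]-4H-chromene | CC(C)(C)[Si](C)(C)O[C@@H]1[C@@H](c2c(OCc5ccccc5)cc3c(c2OCc5ccccc5)[C@H](c4c(OCc5ccccc5)cc(OCc5ccccc5)c6c4O[C@H](c4ccc(OCc5ccccc5)c(OCc5ccccc5)c4)[C@@H](OCc5ccccc5)C6)C=C(c2ccc(OCc5ccccc5)c(OCc5ccccc5)c2)O3)c2c(OCc5ccccc5)cc(OCc5ccccc5)cc2O[C@@H]1c1ccc(OCc5ccccc5)c(OCc5ccccc5)c1 | intermediate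
22 | (2S,3R,4R)-2,3-epoxide of the middle unit of 21, oxirane trans to the C4 substituent (not isolated) | CC(C)(C)[Si](C)(C)O[C@@H]1[C@@H](c2c(OCc5ccccc5)cc3c(c2OCc5ccccc5)[C@H](c4c(OCc5ccccc5)cc(OCc5ccccc5)c6c4O[C@H](c4ccc(OCc5ccccc5)c(OCc5ccccc5)c4)[C@@H](OCc5ccccc5)C6)[C@@H](O7)[C@]7(c2ccc(OCc5ccccc5)c(OCc5ccccc5)c2)O3)c2c(OCc5ccccc5)cc(OCc5ccccc5)cc2O[C@@H]1c1ccc(OCc5ccccc5)c(OCc5ccccc5)c1 | intermediate
23 | (2R,3R,4R)-5,7-bis(benzyloxy)-2-Ar-6-[(2R,3R,4R)-5,7-bis(benzyloxy)-2-Ar-3-(TBS-oxy)chroman-4-yl]-4-[(2R,3S)-3,5,7-tris(benzyloxy)-2-Ar-chroman-8-yl]chroman-3-ol | CC(C)(C)[Si](C)(C)O[C@@H]1[C@@H](c2c(OCc5ccccc5)cc3c(c2OCc5ccccc5)[C@H](c4c(OCc5ccccc5)cc(OCc5ccccc5)c6c4O[C@H](c4ccc(OCc5ccccc5)c(OCc5ccccc5)c4)[C@@H](OCc5ccccc5)C6)[C@@H](O)[C@@H](c2ccc(OCc5ccccc5)c(OCc5ccccc5)c2)O3)c2c(OCc5ccccc5)cc(OCc5ccccc5)cc2O[C@@H]1c1ccc(OCc5ccccc5)c(OCc5ccccc5)c1 | intermediate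
24 | diol: 23 with the top 3-hydroxyl also free | O[C@@H]1[C@@H](c2c(OCc5ccccc5)cc3c(c2OCc5ccccc5)[C@H](c4c(OCc5ccccc5)cc(OCc5ccccc5)c6c4O[C@H](c4ccc(OCc5ccccc5)c(OCc5ccccc5)c4)[C@@H](OCc5ccccc5)C6)[C@@H](O)[C@@H](c2ccc(OCc5ccccc5)c(OCc5ccccc5)c2)O3)c2c(OCc5ccccc5)cc(OCc5ccccc5)cc2O[C@@H]1c1ccc(OCc5ccccc5)c(OCc5ccccc5)c1 | intermediate
25 | 3,4,5-tris(benzyloxy)benzoic acid | O=C(O)c1cc(OCc5ccccc5)c(OCc5ccccc5)c(OCc5ccccc5)c1 | starting material
26 | bis-O-[3,4,5-tris(benzyloxy)benzoyl] derivative of diol 24 at the 3-oxygens of the top and middle units; top (2R,3R,4R), middle (2R,3R,4R), bottom (2R,3S) | O=C(O[C@@H]1[C@@H](c2c(OCc5ccccc5)cc3c(c2OCc5ccccc5)[C@H](c4c(OCc5ccccc5)cc(OCc5ccccc5)c6c4O[C@H](c4ccc(OCc5ccccc5)c(OCc5ccccc5)c4)[C@@H](OCc5ccccc5)C6)[C@@H](OC(=O)c2cc(OCc5ccccc5)c(OCc5ccccc5)c(OCc5ccccc5)c2)[C@@H](c2ccc(OCc5ccccc5)c(OCc5ccccc5)c2)O3)c2c(OCc5ccccc5)cc(OCc5ccccc5)cc2O[C@@H]1c1ccc(OCc5ccccc5)c(OCc5ccccc5)c1)c1cc(OCc5ccccc5)c(OCc5ccccc5)c(OCc5ccccc5)c1 | intermediate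
27 | target; top (2R,3R,4S), middle (2R,3R,4R), bottom (2R,3S) | O=C(O[C@@H]1[C@@H](c2c(O)cc3c(c2O)[C@H](c2c(O)cc(O)c4c2O[C@H](c2ccc(O)c(O)c2)[C@@H](O)C4)[C@@H](OC(=O)c2cc(O)c(O)c(O)c2)[C@@H](c2ccc(O)c(O)c2)O3)c2c(O)cc(O)cc2O[C@@H]1c1ccc(O)c(O)c1)c1cc(O)c(O)c(O)c1 | target

**Totals**
Total steps: 19. Longest linear sequence: 16 (steps 1–9 and 13–19).

**Steps most likely to fail**

Step 13. Ionisation of the very electron-rich carbinol outside the metal's coordination sphere would erode branch and facial selectivity, and O-allylation or slow turnover with two large partners may compete. The fallback sets out from 18 and 13 and returns at 19. Carbinol 18 is converted with methyl chloroformate and pyridine into methyl 1-[(2R,3S)-3,5,7-tris(benzyloxy)-2-Ar-chroman-8-yl]prop-2-en-1-yl carbonate F1. Pd(PPh3)4 then joins it to phenol 13 through oxygen as the linear (E)-3-(chroman-8-yl)allyl aryl ether F2. A thermal aromatic Claisen rearrangement (N,N-diethylaniline, 150 °C) moves the allyl unit to the ortho carbon with allylic transposition. This is ortho-specific but not face-selective, so 19 should form together with its (1S)-epimer F3, and the two diastereomers are separated by chromatography.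

Step 7. The oxirane may ionise to an open oxocarbenium ion before hydride arrives, which would erase the inversion at C2 or divert material to the 3-ketone by hydride shift. The fallback sets out from 9 and returns at 11. OsO4/NMO should dihydroxylate the enol ether anti to the C4 aryl, and the hemiketal opens to (2R,3R)-1-Ar-3-[2,4-bis(benzyloxy)-6-hydroxyphenyl]-3-[2,6-bis(benzyloxy)-4-(methoxymethoxy)phenyl]-2-hydroxypropan-1-one F4. Zn(BH4)2 should reduce the ketone under chelation control to the anti diol, (1S,2R,3R)-1-Ar-3-[2,4-bis(benzyloxy)-6-hydroxyphenyl]-3-[2,6-bis(benzyloxy)-4-(methoxymethoxy)phenyl]propane-1,2-diol F5. A Mitsunobu cyclodehydration (PPh3, DIAD) then lets the phenol displace the benzylic hydroxyl with inversion, closing ring C as the 2,3-cis alcohol 11.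

Step 6. The ester carbonyl may simply be ethylidenated without ring closure, and traces of acid could move the new double bond toward C4 with loss of that centre. The fallback sets out from 8 and returns at 9. Cp2TiMe2 (toluene, 65 °C) methylenates the ester to the enol ether 1,5-bis(benzyloxy)-2-{(1S)-1-[2,6-bis(benzyloxy)-4-(methoxymethoxy)phenyl]prop-2-en-1-yl}-3-[(1-Ar-ethenyl)oxy]benzene F6. The second-generation Grubbs catalyst (toluene, 70 °C) then closes ring C by ring-closing metathesis between the enol ether and the vinyl group.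

Further compounds
F1 | step 13 | methyl 1-[(2R,3S)-3,5,7-tris(benzyloxy)-2-Ar-chroman-8-yl]prop-2-en-1-yl carbonate, both C-1 epimers | C=CC(OC(=O)OC)c1c(OCc5ccccc5)cc(OCc5ccccc5)c2c1O[C@H](c1ccc(OCc5ccccc5)c(OCc5ccccc5)c1)[C@@H](OCc5ccccc5)C2
F2 | step 13 | O-[(2E)-3-{(2R,3S)-3,5,7-tris(benzyloxy)-2-Ar-chroman-8-yl}prop-2-en-1-yl] ether of phenol 13 | CC(C)(C)[Si](C)(C)O[C@@H]1[C@@H](c4c(OCc5ccccc5)cc(OC/C=C/c6c(OCc5ccccc5)cc(OCc5ccccc5)c7c6O[C@H](c6ccc(OCc5ccccc5)c(OCc5ccccc5)c6)[C@@H](OCc5ccccc5)C7)cc4OCc5ccccc5)c2c(OCc5ccccc5)cc(OCc5ccccc5)cc2O[C@@H]1c1ccc(OCc5ccccc5)c(OCc5ccccc5)c1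
F3 | step 13 | (1S)-epimer of 19 at the allylic methine | CC(C)(C)[Si](C)(C)O[C@@H]1[C@@H](c2c(OCc5ccccc5)cc(O)c(c2OCc5ccccc5)[C@@H](c4c(OCc5ccccc5)cc(OCc5ccccc5)c6c4O[C@H](c4ccc(OCc5ccccc5)c(OCc5ccccc5)c4)[C@@H](OCc5ccccc5)C6)C=C)c2c(OCc5ccccc5)cc(OCc5ccccc5)cc2O[C@@H]1c1ccc(OCc5ccccc5)c(OCc5ccccc5)c1
F4 | step 7 | (2R,3R)-1-Ar-3-[2,4-bis(benzyloxy)-6-hydroxyphenyl]-3-[2,6-bis(benzyloxy)-4-(methoxymethoxy)phenyl]-2-hydroxypropan-1-one | O[C@@H](C(=O)c1ccc(OCc5ccccc5)c(OCc5ccccc5)c1)[C@@H](c4c(OCc5ccccc5)cc(OCOC)cc4OCc5ccccc5)c2c(OCc5ccccc5)cc(OCc5ccccc5)cc2O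
F5 | step 7 | (1S,2R,3R)-1-Ar-3-[2,4-bis(benzyloxy)-6-hydroxyphenyl]-3-[2,6-bis(benzyloxy)-4-(methoxymethoxy)phenyl]propane-1,2-diol | O[C@@H]([C@@H](O)c1ccc(OCc5ccccc5)c(OCc5ccccc5)c1)[C@@H](c4c(OCc5ccccc5)cc(OCOC)cc4OCc5ccccc5)c2c(OCc5ccccc5)cc(OCc5ccccc5)cc2O
F6 | step 6 | 1,5-bis(benzyloxy)-2-{(1S)-1-[2,6-bis(benzyloxy)-4-(methoxymethoxy)phenyl]prop-2-en-1-yl}-3-[(1-Ar-ethenyl)oxy]benzene | C=C[C@@H](c1c(OCc5ccccc5)cc(OCOC)cc1OCc5ccccc5)c1c(OCc5ccccc5)cc(OCc5ccccc5)cc1OC(=C)c1ccc(OCc5ccccc5)c(OCc5ccccc5)c1
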